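**Retrosynthetic overview**
1. Feature: number each phloroglucinol ring A as C1 (aroyl carbon), C2 (OH), C3 (bridge carbon), C4 (OMe), C5 (H), C6 (OH). The atoms C5–C4–C3–CH2–C3′–C4′–C5′ then form one unbranched seven-carbon chain, oxygenated only at C4 and C4′. This is the skeleton of heptane-2,6-dione, with its two oxygens where the two A-ring methyl ethers sit, and C6–C1–C2 of each ring is a malonyl unit.
2. Last disconnection: the two C1–C(=O) bonds, leading to the C1,C1′-dilithiated MOM-protected diarylmethane core and a B-ring aldehyde made from 2,4-dihydroxy-6-methylbenzaldehyde.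
3. Key disconnection: C5–C6 and C2–C3 in both A rings, leading to 2,6-dimethoxyhepta-1,6-diene and two malonyl dichlorides.
4. The bis(methyl enol ether) comes regiospecifically from dimethyl glutarate by double ester methylenation. This avoids acid treatment of the aldol-prone 1,5-diketone.
5. Ring order: rings A and A′ are formed together from the acyclic chain in step 2. Rings B and B′ are brought in preformed in step 6.

Key step: step 2

Remark on the chemistry: the target has no stereocentre, and rotation about its aryl–CO and aryl–CH2 bonds is taken to be fast at room temperature. The compound is therefore achiral and no enantiocontrol is needed.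

**Step 1**
Reactants: 1 dimethyl glutarate
Product: 2 2,6-dimethoxyhepta-1,6-diene
Conditions: Cp2TiMe2 (5 equiv), toluene, 70 °C, dark; pentane, filtration through basic Al2O3; distillation from K2CO3
Reagents that add atoms: dimethyltitanocene (Petasis reagent), C[Ti+2]C.c1cc[cH-]c1.c1cc[cH-]c1
Why: Petasis methylenation, in which thermally generated Cp2Ti=CH2 converts each ester C=O through an oxatitanacyclobutane into a 1,1-disubstituted methyl enol ether, so both double bonds are fixed at the chain termini and the non-acidic medium avoids enol ether isomerisation and the intramolecular aldol condensation of the parent 1,5-diketone.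

**Step 2**
Reactants: 2 2,6-dimethoxyhepta-1,6-diene; 3 malonyl dichloride (two molecules enter the product)
Product: 5 bis(2,4-dihydroxy-6-methoxyphenyl)methane, via bis(methoxyenone) diacyl dichloride 4 (not isolated)
Conditions: 3 (2.4 equiv), 2,6-di-tert-butyl-4-methylpyridine (5 equiv), toluene, −30 °C, slow addition of 2 (high dilution); → rt; then 70 °C; aq. NaHCO3/MeOH work-up
Reagents that add atoms: none
Why: Proposed new method: each terminal =CH2 (future C5) attacks a carbonyl of 3 (future C6) and the resulting O-methyl oxocarbenium ion gives up a proton to the hindered pyridine, the known C-acylation of enol ethers to β-alkoxy enones, which delivers 4 with both methyl ethers intact. In the favoured E-enone the allylic CH2 (future C3), and not the methoxy oxygen, lies cis to the acyl chain, so pyridinium-buffered enolisation towards C3 gives a methoxy-dienol whose C3 terminus attacks C2 of the remaining acid chloride or of the acylketene formed from it by loss of HCl. Each of the two rings closes by a 6-(enolendo)-exo-trig C-acylation (in the ketene variant a 6π electrocyclisation of a dienylketene), and tautomerisation of the cyclohexadienone to the 3,5-dihydroxyanisole makes the closure irreversible and converts the labile enol methyl ether into a robust aryl methyl ether at C4, next to the bridge. The closest known reaction type is the Effenberger α,α′-annulation of ketone methyl enol ethers with malonyl dichloride, which without base expels MeCl and with acyclic ketones drifts to 4-hydroxy-2-pyrones, so that retention of the methyl group, the open-chain substrate and the twofold closure are the unproven elements. No stereocentre is created, and the selectivities needed are C- over O-closure and proton loss over chloride demethylation, which rest on the O-methyl cap and E geometry of 4, on C3 being the only γ-carbon of each vinylogous ester, and on a base too hindered to be acylated whose hydrochloride leaves the toluene solution as a solid. Slow addition of 2 to an excess of 3 at high dilution should keep one malonyl unit from linking two enol ether termini.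

**Step 3**
Reactants: 5 bis(2,4-dihydroxy-6-methoxyphenyl)methane
Product: 6 bis[6-methoxy-2,4-bis(methoxymethoxy)phenyl]methane
Conditions: MOMCl (6 equiv), iPr2NEt (8 equiv), CH2Cl2, 0 °C → rt
Reagents that add atoms: chloromethyl methyl ether (MOMCl), COCCl
Why: Williamson-type O-alkylation of the four phenols with MOMCl under amine base is routine for phloroglucinol ethers, avoids C-alkylation of the electron-rich rings, and installs the directing groups for step 6.

**Step 4**
Reactants: 7 2,4-dihydroxy-6-methylbenzaldehyde
Product: 8 2-hydroxy-4-(methoxymethoxy)-6-methylbenzaldehyde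
Conditions: MOMCl (1.05 equiv), iPr2NEt (1.2 equiv), CH2Cl2, 0 °C
Reagents that add atoms: chloromethyl methyl ether (MOMCl), COCCl
Why: Regioselective O-alkylation, because the 2-OH is held in a hydrogen bond to the aldehyde and one equivalent of MOMCl should react at the free, more acidic 4-OH.

**Step 5**
Reactants: 8 2-hydroxy-4-(methoxymethoxy)-6-methylbenzaldehyde
Product: 9 2-methoxy-4-(methoxymethoxy)-6-methylbenzaldehyde
Conditions: MeI (2 equiv), K2CO3 (2 equiv), DMF, rt
Reagents that add atoms: iodomethane, CI
Why: Williamson ether synthesis, in which carbonate in DMF deprotonates the chelated phenol and MeI methylates it while aldehyde and MOM ether stay untouched.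

**Step 6**
Reactants: 6 bis[6-methoxy-2,4-bis(methoxymethoxy)phenyl]methane; 9 2-methoxy-4-(methoxymethoxy)-6-methylbenzaldehyde (two molecules enter the product)
Product: 11 hexa-MOM bis(diarylcarbinol) as a meso/dl mixture, via dilithiated tetra-MOM core 10 (not isolated)
Conditions: n-BuLi (2.4 equiv), TMEDA (2.4 equiv), THF, 0 °C; then 9 (2.6 equiv), −78 °C → 0 °C; H2O
Reagents that add atoms: none
Why: Directed ortho-metalation followed by 1,2-addition, in which C1–H of each ring is the only position flanked by two chelating MOM ethers and so outranks C5–H (OMe/OMOM) and the electron-rich, twisted bridge CH2, the aryllithium then adds to the non-enolisable aldehyde, and the two new carbinol centres are formed without control because both are erased in step 7.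

**Step 7**
Reactants: 11 hexa-MOM bis(diarylcarbinol)
Product: 12 hexa-MOM bis(benzophenone)
Conditions: Dess–Martin periodinane (3 equiv), pyridine (6 equiv), CH2Cl2, 0 °C → rt
Reagents that add atoms: none
Why: Dess–Martin oxidation handles secondary diarylcarbinols with four ortho substituents, the pyridine buffer protects the MOM ethers and the easily ionised carbinols, and both stereocentres disappear.

**Step 8**
Reactants: 12 hexa-MOM bis(benzophenone)
Product: 13 digriseophene A
Conditions: HCl (1.25 M in MeOH), MeOH–THF, 40 °C, dilute, N2 sweep
Reagents that add atoms: none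
Why: Acid-catalysed transacetalisation of the six aryl MOM ethers to dimethoxymethane is standard, the aryl methyl ethers, diaryl ketones and bridge tolerate dilute methanolic HCl, and dilution with removal of the volatile acetal keeps formaldehyde equivalents away from the free C5 positions.

**Compound list**
1 | dimethyl glutarate (dimethyl pentanedioate) | COC(=O)CCCC(=O)OC | starting material
2 | 2,6-dimethoxyhepta-1,6-diene | C=C(OC)CCCC(=C)OC | intermediate
3 | malonyl dichloride | O=C(Cl)CC(=O)Cl | starting material
4 | (4E,9E)-5,9-dimethoxy-3,11-dioxotrideca-4,9-dienedioyl dichloride | O=C(Cl)CC(=O)/C=C(/OC)CCC/C(OC)=C\C(=O)CC(=O)Cl | intermediate (not isolated)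
5 | bis(2,4-dihydroxy-6-methoxyphenyl)methane | COc1cc(O)cc(O)c1Cc1c(OC)cc(O)cc1O | intermediate
6 | bis[6-methoxy-2,4-bis(methoxymethoxy)phenyl]methane | COCOc1cc(OC)c(Cc2c(OC)cc(OCOC)cc2OCOC)c(OCOC)c1 | intermediate
7 | 2,4-dihydroxy-6-methylbenzaldehyde | Cc1cc(O)cc(O)c1C=O | starting material
8 | 2-hydroxy-4-(methoxymethoxy)-6-methylbenzaldehyde | COCOc1cc(C)c(C=O)c(O)c1 | intermediate
9 | 2-methoxy-4-(methoxymethoxy)-6-methylbenzaldehyde | COCOc1cc(C)c(C=O)c(OC)c1 | intermediate
10 | bis[3-lithio-6-methoxy-2,4-bis(methoxymethoxy)phenyl]methane | [Li]c1c(OCOC)cc(OC)c(Cc2c(OC)cc(OCOC)c([Li])c2OCOC)c1OCOC | intermediate (not isolated)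
11 | {methylenebis[4-methoxy-2,6-bis(methoxymethoxy)-3,1-phenylene]}bis{[2-methoxy-4-(methoxymethoxy)-6-methylphenyl]methanol}, meso/dl mixture | COCOc1cc(C)c(C(O)c2c(OCOC)cc(OC)c(Cc3c(OC)cc(OCOC)c(C(O)c4c(C)cc(OCOC)cc4OC)c3OCOC)c2OCOC)c(OC)c1 | intermediate
12 | {methylenebis[4-methoxy-2,6-bis(methoxymethoxy)-3,1-phenylene]}bis{[2-methoxy-4-(methoxymethoxy)-6-methylphenyl]methanone} | COCOc1cc(C)c(C(=O)c2c(OCOC)cc(OC)c(Cc3c(OC)cc(OCOC)c(C(=O)c4c(C)cc(OCOC)cc4OC)c3OCOC)c2OCOC)c(OC)c1 | intermediate
13 | digriseophene A, {methylenebis[2,6-dihydroxy-4-methoxy-3,1-phenylene]}bis[(4-hydroxy-2-methoxy-6-methylphenyl)methanone] | COc1cc(O)c(C(=O)c2c(C)cc(O)cc2OC)c(O)c1Cc1c(OC)cc(O)c(C(=O)c2c(C)cc(O)cc2OC)c1O | target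

**Total step count:** 8
**Longest linear sequence:** 6 (steps 1, 2, 3, 6, 7, 8)

**Steps most likely to fail**

**Step 2.**
- What may go wrong: chloride may attack the O-methyl oxocarbenium ions, after which the freed ketone oxygen closes onto the acid chloride to give pyrones. One malonyl unit may link two enol ether termini, and traces of acid may oligomerise 2.
- Fallback: it uses only known chemistry, gives up the de novo arene construction, sets out from 9 and comes back to the route at 13.
- Commercial 5-methoxyresorcinol is protected with MOMCl/iPr2NEt to 1-methoxy-3,5-bis(methoxymethoxy)benzene F1. This is lithiated between the two MOM ethers (n-BuLi, THF, 0 °C) and added to 9 to give [4-methoxy-2,6-bis(methoxymethoxy)phenyl][2-methoxy-4-(methoxymethoxy)-6-methylphenyl]methanol F2.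
- Dess–Martin oxidation gives [4-methoxy-2,6-bis(methoxymethoxy)phenyl][2-methoxy-4-(methoxymethoxy)-6-methylphenyl]methanone F3. Methanolic HCl then frees (2,6-dihydroxy-4-methoxyphenyl)(4-hydroxy-2-methoxy-6-methylphenyl)methanone F4.
- The two open A-ring positions of F4 are equivalent. Half an equivalent of aqueous formaldehyde with catalytic KOH, the classical methylene-bis(acylphloroglucinol) condensation, should therefore join two molecules at C3 to give 13.

**Step 6.**
- What may go wrong: the second metalation may stay incomplete, protons may be abstracted from the bridge CH2 or from C5, and the addition may stall after one aldehyde because of crowding.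
- Fallback: it replaces deprotonation by halogen–metal exchange, sets out from 5 and comes back to the route at 10.
- Iodination of 5 with I2/NaHCO3 in aqueous THF at 0 °C should place iodine between the two hydroxy groups of each ring, as in the 2-selective iodination of resorcinols. This gives 4,4′-methylenebis(2-iodo-5-methoxybenzene-1,3-diol) F5.
- MOMCl/iPr2NEt converts F5 into bis[3-iodo-6-methoxy-2,4-bis(methoxymethoxy)phenyl]methane F6, which can be purified.
- Iodine–lithium exchange with n-BuLi at −78 °C, where C–H deprotonation does not compete, then gives regiodefined 10 for the addition to 9.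

**Step 1.**
- What may go wrong: the second ester may be methylenated incompletely. The enol ether may hydrolyse or its double bonds may migrate while titanium residues are removed, and the volatile product may be lost.
- Fallback: it builds the enol ethers from the diketone instead, sets out from 1 and comes back to the route at 2.
- MeNH(OMe)·HCl/iPrMgCl converts 1 into N1,N5-dimethoxy-N1,N5-dimethylpentanediamide F7. MeMgBr then gives heptane-2,6-dione F8, which can also be bought.
- Trimethyl orthoformate with catalytic TsOH in MeOH at rt gives 2,2,6,6-tetramethoxyheptane F9.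
- TMSOTf/iPr2NEt in CH2Cl2 at −20 °C removes one methanol equivalent per ketal by kinetic deprotonation at the methyl groups, which should give the terminal bis(enol ether) 2.

**Further compounds**
F1 | step 2 | 1-methoxy-3,5-bis(methoxymethoxy)benzene | COCOc1cc(OC)cc(OCOC)c1
F2 | step 2 | [4-methoxy-2,6-bis(methoxymethoxy)phenyl][2-methoxy-4-(methoxymethoxy)-6-methylphenyl]methanol (racemic) | COCOc1cc(C)c(C(O)c2c(OCOC)cc(OC)cc2OCOC)c(OC)c1
F3 | step 2 | [4-methoxy-2,6-bis(methoxymethoxy)phenyl][2-methoxy-4-(methoxymethoxy)-6-methylphenyl]methanone | COCOc1cc(C)c(C(=O)c2c(OCOC)cc(OC)cc2OCOC)c(OC)c1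
F4 | step 2 | (2,6-dihydroxy-4-methoxyphenyl)(4-hydroxy-2-methoxy-6-methylphenyl)methanone | COc1cc(O)c(C(=O)c2c(C)cc(O)cc2OC)c(O)c1
F5 | step 6 | 4,4′-methylenebis(2-iodo-5-methoxybenzene-1,3-diol) | COc1cc(O)c(I)c(O)c1Cc1c(OC)cc(O)c(I)c1O
F6 | step 6 | bis[3-iodo-6-methoxy-2,4-bis(methoxymethoxy)phenyl]methane | COCOc1cc(OC)c(Cc2c(OC)cc(OCOC)c(I)c2OCOC)c(OCOC)c1I
F7 | step 1 | N1,N5-dimethoxy-N1,N5-dimethylpentanediamide | CON(C)C(=O)CCCC(=O)N(C)OC
F8 | step 1 | heptane-2,6-dione | CC(=O)CCCC(C)=O
F9 | step 1 | 2,2,6,6-tetramethoxyheptane | COC(C)(OC)CCCC(C)(OC)OC
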